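## Retrosynthetic overview

1. The target is 2-[(2R,12R)-2,12-diacetoxytridecyl]-4,6-dihydroxybenzoic acid. The CO2H is put on last (Vilsmeier–Haack CHO, then NaClO2) on the free 5-alkylresorcinol, so no ester ever sits ortho to the C2 oxygen of the chain and no dihydroisocoumarin can form.
2. Key disconnection: the aryl–CH2 bond, made by nickel-catalysed radical cross-electrophile coupling of a 3,5-bis(silyloxy)phenyl bromide with the terminal (R)-epoxide that already carries the whole C13 chain and the C12 carbinol. C2 comes unchanged from the epoxide, and both acetates go on in the same flask.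
3. Aryl bromide ⇒ resorcinol (O-silylation, then iridium-catalysed C–H borylation at C5 and CuBr2).
4. Epoxy alcohol ⇒ (R)-propylene oxide + 7-bromohept-1-ene + (R)-epichlorohydrin: two copper-catalysed Grignard epoxide openings, linked by a radical anti-Markovnikov HBr addition.
5. Rings: the benzene ring is bought with resorcinol and no carbocycle is built. The only ring made is the oxirane (step 5), which is opened again in the key step (step 6).

Assumption: chain positions are numbered C1 (benzylic CH2) to C13 (terminal CH3), and the SMILES is read as (2R,12R).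

## Route

Step 1
Reactants: 1 resorcinol (benzene-1,3-diol)
Product: 2 1,3-bis(triisopropylsilyloxy)benzene
Conditions: TIPSCl (2.3 equiv), imidazole (5 equiv), DMF, 25 °C
Reagents that add atoms: chlorotriisopropylsilane (TIPSCl), CC(C)[Si](Cl)(C(C)C)C(C)C
Why: Imidazole-promoted O-silylation of both phenols (silyl ether protection); the bulky TIPS groups leave only C5–H unhindered for step 2 and survive aqueous CuBr2 and the reductive coupling.

Step 2
Reactants: 2 1,3-bis(triisopropylsilyloxy)benzene
Product: 4 1-bromo-3,5-bis(triisopropylsilyloxy)benzene, via arylboronic ester 3 (not isolated)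
Conditions: B2pin2 (1.0 equiv), [Ir(OMe)(cod)]2 (1.5 mol%), 4,4'-di-tert-butyl-2,2'-bipyridine (3 mol%), THF, 80 °C; solvent removed; then CuBr2 (3 equiv), MeOH/THF/H2O, 80 °C
Reagents that add atoms: copper dibromide (CuBr2), Br[Cu]Br
Why: Sterically controlled iridium-catalysed aromatic C–H borylation touches only the C–H with no ortho substituent (C5), and copper-mediated bromodeboronation in the same flask gives the meta bromide that electrophilic bromination cannot reach.

Step 3
Reactants: 5 7-bromohept-1-ene; 6 (R)-propylene oxide [(2R)-2-methyloxirane]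
Product: 8 (2R)-dec-9-en-2-ol, via hept-6-enylmagnesium bromide 7 (not isolated)
Conditions: Mg, THF, 25 °C; then CuI (5 mol%), 6, −30 → 0 °C; then H2O
Reagents that add atoms: none
Why: Copper-catalysed Grignard opening of a terminal epoxide at its CH2 terminus (SN2); the carbinol stereocentre (later C12) is the untouched stereocentre of (R)-propylene oxide.

Step 4
Reactants: 8 (2R)-dec-9-en-2-ol
Product: 9 (2R)-10-bromodecan-2-ol
Conditions: HBr (gas), (PhCO2)2 (5 mol%), hexane, 0 °C
Reagents that add atoms: hydrogen bromide, Br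
Why: Kharasch anti-Markovnikov radical-chain hydrobromination of the terminal alkene (Br atom adds to the CH2 end, the secondary radical takes H from HBr), precedented for alkenols with a free OH; the stereocentre is not touched.

Step 5
Reactants: 9 (2R)-10-bromodecan-2-ol; 10 (R)-epichlorohydrin [(2R)-2-(chloromethyl)oxirane]
Product: 14 (2R)-11-[(2R)-oxiran-2-yl]undecan-2-ol, via bromo alkoxide 11 (not isolated), via alkoxide Grignard reagent 12 (not isolated), via chlorohydrin 13 (not isolated)
Conditions: i-PrMgCl (1.0 equiv), THF, −20 °C; Mg, 40 °C; then CuI (10 mol%), 10, −40 → −10 °C; then 3 M aq. NaOH, 25 °C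
Reagents that add atoms: none
Why: Normant-type alkoxide Grignard reagent (OH masked as its magnesium alkoxide), copper-catalysed opening of epichlorohydrin at the epoxide CH2, then intramolecular Williamson closure of the chlorohydrin; the oxirane stereocentre (later C2) is the retained C–O stereocentre of (R)-epichlorohydrin.

Step 6
Reactants: 4 1-bromo-3,5-bis(triisopropylsilyloxy)benzene (1.3 equiv); 14 (2R)-11-[(2R)-oxiran-2-yl]undecan-2-ol
Product: 17 (2R,12R)-1-[3,5-bis(triisopropylsilyloxy)phenyl]tridecane-2,12-diyl diacetate, via iodohydrin 15 (not isolated), via diol 16 (not isolated)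
Conditions: NiI2 (10 mol%), 2,2'-bipyridine (10 mol%), NaI (25 mol%), Et3N·HCl (1.2 equiv), Zn dust (2 equiv), DMPU, 25 °C; then Et3N, DMAP (cat.), Ac2O, 25 °C
Reagents that add atoms: acetic anhydride (Ac2O), CC(=O)OC(C)=O
Why: Weix-type nickel-catalysed reductive cross-electrophile coupling of an aryl bromide with a terminal epoxide under iodide co-catalysis: iodide opens the epoxide at CH2 to 15, nickel turns its C–I bond into a primary alkyl radical that is captured by the arylnickel species and reductively eliminated to the aryl–CH2 bond, so the C2 carbinol keeps the (R) configuration of the epoxide, and the DMAP-catalysed acetylation breaks neither C–O bond.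

Step 7
Reactants: 17 (2R,12R)-1-[3,5-bis(triisopropylsilyloxy)phenyl]tridecane-2,12-diyl diacetate
Product: 18 (2R,12R)-1-(3,5-dihydroxyphenyl)tridecane-2,12-diyl diacetate
Conditions: TBAF (2.4 equiv), AcOH (3 equiv), THF, 0 → 25 °C
Reagents that add atoms: none
Why: Fluoride-mediated cleavage of aryl silyl ethers (Si–F bond formation), buffered with AcOH so that the phenoxides are protonated at once and the secondary acetates are neither cleaved nor moved.

Step 8
Reactants: 18 (2R,12R)-1-(3,5-dihydroxyphenyl)tridecane-2,12-diyl diacetate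
Product: 20 (2R,12R)-1-(2-formyl-3,5-dihydroxyphenyl)tridecane-2,12-diyl diacetate, via iminium salt 19 (not isolated)
Conditions: POCl3 (1.5 equiv), DMF (3 equiv), MeCN, 0 → 25 °C; then H2O, 40 °C
Reagents that add atoms: N,N-dimethylformamide (DMF), CN(C)C=O; water, O
Why: Vilsmeier–Haack formylation of a 5-alkylresorcinol goes para to one OH and ortho to the other, at the ring position next to the alkyl chain (as orcinol gives orcylaldehyde); water hydrolyses iminium salt 19 to the aldehyde and the acetates are inert.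

Step 9
Reactants: 20 (2R,12R)-1-(2-formyl-3,5-dihydroxyphenyl)tridecane-2,12-diyl diacetate
Product: 21 2-[(2R,12R)-2,12-diacetoxytridecyl]-4,6-dihydroxybenzoic acid
Conditions: NaClO2 (2 equiv), NaH2PO4 (3 equiv), 2-methylbut-2-ene (20 equiv), t-BuOH/THF/H2O, 0 → 25 °C
Reagents that add atoms: NaClO2 (sodium chlorite), [Na+].[O-]Cl=O
Why: Pinnick (Lindgren–Kraus) chlorite oxidation of the aldehyde to the acid with 2-methylbut-2-ene as hypochlorite scavenger, mild enough (pH about 4, 25 °C or below) to keep both acetates, the free phenols and the decarboxylation-prone acid intact; no stereocentre is touched.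

## Compound list

1 | resorcinol (benzene-1,3-diol) | Oc1cccc(O)c1 | starting material
2 | 1,3-bis(triisopropylsilyloxy)benzene | CC(C)[Si](Oc1cccc(O[Si](C(C)C)(C(C)C)C(C)C)c1)(C(C)C)C(C)C | intermediate
3 | 2-[3,5-bis(triisopropylsilyloxy)phenyl]-4,4,5,5-tetramethyl-1,3,2-dioxaborolane | CC(C)[Si](Oc1cc(O[Si](C(C)C)(C(C)C)C(C)C)cc(B2OC(C)(C)C(C)(C)O2)c1)(C(C)C)C(C)C | intermediate
4 | 1-bromo-3,5-bis(triisopropylsilyloxy)benzene | CC(C)[Si](Oc1cc(Br)cc(O[Si](C(C)C)(C(C)C)C(C)C)c1)(C(C)C)C(C)C | intermediate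
5 | 7-bromohept-1-ene | C=CCCCCCBr | starting material
6 | (R)-propylene oxide, (2R)-2-methyloxirane | C[C@@H]1CO1 | starting material
7 | hept-6-en-1-ylmagnesium bromide | C=CCCCCC[Mg]Br | intermediate
8 | (2R)-dec-9-en-2-ol | C[C@@H](O)CCCCCCC=C | intermediate
9 | (2R)-10-bromodecan-2-ol | C[C@@H](O)CCCCCCCCBr | intermediate
10 | (R)-epichlorohydrin, (2R)-2-(chloromethyl)oxirane | ClC[C@H]1CO1 | starting material
11 | chloromagnesium (2R)-10-bromodecan-2-olate | C[C@@H](O[Mg]Cl)CCCCCCCCBr | intermediate
12 | [(9R)-9-(chloromagnesiooxy)decyl]magnesium bromide | C[C@@H](O[Mg]Cl)CCCCCCCC[Mg]Br | intermediate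
13 | (2R,12R)-1-chlorotridecane-2,12-diol (in the flask first as its magnesium alkoxide) | C[C@@H](O)CCCCCCCCC[C@@H](O)CCl | intermediate
14 | (2R)-11-[(2R)-oxiran-2-yl]undecan-2-ol | C[C@@H](O)CCCCCCCCC[C@@H]1CO1 | intermediate
15 | (2R,12R)-1-iodotridecane-2,12-diol | C[C@@H](O)CCCCCCCCC[C@@H](O)CI | intermediate
16 | (2R,12R)-1-[3,5-bis(triisopropylsilyloxy)phenyl]tridecane-2,12-diol | C[C@@H](O)CCCCCCCCC[C@@H](O)Cc1cc(O[Si](C(C)C)(C(C)C)C(C)C)cc(O[Si](C(C)C)(C(C)C)C(C)C)c1 | intermediate
17 | (2R,12R)-1-[3,5-bis(triisopropylsilyloxy)phenyl]tridecane-2,12-diyl diacetate | CC(=O)O[C@H](CCCCCCCCC[C@@H](C)OC(C)=O)Cc1cc(O[Si](C(C)C)(C(C)C)C(C)C)cc(O[Si](C(C)C)(C(C)C)C(C)C)c1 | intermediate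
18 | (2R,12R)-1-(3,5-dihydroxyphenyl)tridecane-2,12-diyl diacetate | CC(=O)O[C@H](CCCCCCCCC[C@@H](C)OC(C)=O)Cc1cc(O)cc(O)c1 | intermediate
19 | N-{2-[(2R,12R)-2,12-diacetoxytridecyl]-4,6-dihydroxybenzylidene}-N-methylmethanaminium chloride | CC(=O)O[C@H](CCCCCCCCC[C@@H](C)OC(C)=O)Cc1cc(O)cc(O)c1C=[N+](C)C.[Cl-] | intermediate
20 | (2R,12R)-1-(2-formyl-3,5-dihydroxyphenyl)tridecane-2,12-diyl diacetate | CC(=O)O[C@H](CCCCCCCCC[C@@H](C)OC(C)=O)Cc1cc(O)cc(O)c1C=O | intermediate
21 | 2-[(2R,12R)-2,12-diacetoxytridecyl]-4,6-dihydroxybenzoic acid | CC(=O)O[C@H](CCCCCCCCC[C@@H](C)OC(C)=O)Cc1cc(O)cc(O)c1C(=O)O | target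

## Step count and weak points

Total steps: 9 (arene branch: steps 1–2; chain branch: steps 3–5; after union: steps 6–9).
Longest linear sequence: 7 steps (5 → 8 → 9 → 14 → 17 → 18 → 20 → 21, steps 3–9).

The three steps most likely to fail:

Step 6 (nickel-catalysed aryl bromide/epoxide coupling). The iodohydrin may form slowly next to chloride, and 4 may homocouple or be reduced. The fallback sets out from 14 and comes back at 17. LiBr/AcOH in THF at 25 °C opens 14 at its CH2 terminus to (2R,12R)-1-bromotridecane-2,12-diol F1. Ac2O, pyridine and DMAP turn this into (2R,12R)-1-bromotridecane-2,12-diyl diacetate F2. F2 and 4 are then joined by silyl-radical metallaphotoredox cross-electrophile coupling: NiCl2·glyme, 4,4'-di-tert-butyl-2,2'-bipyridine, Ir[dF(CF3)ppy]2(dtbbpy)PF6, (Me3Si)3SiH, Na2CO3, DME, blue LEDs, 25 °C. The silyl radical abstracts bromine from F2 and the primary radical is arylated on nickel, which gives 17 directly with the acetates already in place.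

Step 5 (Grignard reagent formed next to a magnesium alkoxide). Insertion may be sluggish or the reagent may aggregate. The fallback sets out from 9 and comes back at 14. TBSCl and imidazole in DMF give tert-butyl{[(2R)-10-bromodecan-2-yl]oxy}dimethylsilane F3. Mg in THF gives the ordinary Grignard reagent {(9R)-9-[(tert-butyldimethylsilyl)oxy]decyl}magnesium bromide F4. With CuI (10 mol%) this opens 10 at −40 °C to (2R,12R)-12-[(tert-butyldimethylsilyl)oxy]-1-chlorotridecan-2-ol F5. Aqueous NaOH closes F5 to tert-butyldimethyl({(2R)-11-[(2R)-oxiran-2-yl]undecan-2-yl}oxy)silane F6, and TBAF in THF at 25 °C returns 14.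

Step 9 (chlorite oxidation of an unprotected, very electron-rich salicylaldehyde). Ring chlorination or a slow reaction of the hydrogen-bonded aldehyde are the dangers. The fallback sets out from 20 and comes back at 21. BnBr and K2CO3 in DMF at 50 °C give (2R,12R)-1-[3,5-bis(benzyloxy)-2-formylphenyl]tridecane-2,12-diyl diacetate F7. The same NaClO2/NaH2PO4/2-methylbut-2-ene oxidation, now on a ring without free phenols, gives 2,4-bis(benzyloxy)-6-[(2R,12R)-2,12-diacetoxytridecyl]benzoic acid F8. Hydrogenolysis (H2, Pd/C, EtOAc, 25 °C) removes both benzyl groups and leaves the acetates, giving 21.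

Further compounds
F1 | step 6 | (2R,12R)-1-bromotridecane-2,12-diol | C[C@@H](O)CCCCCCCCC[C@@H](O)CBr
F2 | step 6 | (2R,12R)-1-bromotridecane-2,12-diyl diacetate | CC(=O)O[C@H](CCCCCCCCC[C@@H](C)OC(C)=O)CBr
F3 | step 5 | tert-butyl{[(2R)-10-bromodecan-2-yl]oxy}dimethylsilane | C[C@@H](O[Si](C)(C)C(C)(C)C)CCCCCCCCBr
F4 | step 5 | {(9R)-9-[(tert-butyldimethylsilyl)oxy]decyl}magnesium bromide | C[C@@H](O[Si](C)(C)C(C)(C)C)CCCCCCCC[Mg]Br
F5 | step 5 | (2R,12R)-12-[(tert-butyldimethylsilyl)oxy]-1-chlorotridecan-2-ol | C[C@@H](O[Si](C)(C)C(C)(C)C)CCCCCCCCC[C@@H](O)CCl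
F6 | step 5 | tert-butyldimethyl({(2R)-11-[(2R)-oxiran-2-yl]undecan-2-yl}oxy)silane | C[C@@H](O[Si](C)(C)C(C)(C)C)CCCCCCCCC[C@@H]1CO1
F7 | step 9 | (2R,12R)-1-[3,5-bis(benzyloxy)-2-formylphenyl]tridecane-2,12-diyl diacetate | CC(=O)O[C@H](CCCCCCCCC[C@@H](C)OC(C)=O)Cc1cc(OCc2ccccc2)cc(OCc2ccccc2)c1C=O
F8 | step 9 | 2,4-bis(benzyloxy)-6-[(2R,12R)-2,12-diacetoxytridecyl]benzoic acid | CC(=O)O[C@H](CCCCCCCCC[C@@H](C)OC(C)=O)Cc1cc(OCc2ccccc2)cc(OCc2ccccc2)c1C(=O)O
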